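The runs are calculated from invented constants, noise included.

I began from a one-step world, E + Q <-> X, in which 0.180 M of the reagent Q against 0.20 M of the substrate E allowed X up to 90.0% of the E charged.

| flask | E | Q | remark | time |
|---|---|---|---|---|
| elm | 0.20 M | 0.18 M | the very flask that is asked about, followed so far |  |
| flask | 0.20 M | 0.180 M |  | 15 d |

elm run (percent of the E charged)

| time / d | X / % |
|---|---|
| 0.104 | 19 |
| 0.208 | 25 |
| 0.500 | 31 |
| 1.25 | 23 |
| 2.50 | 13 |
| 6.00 | 0 |

(standard deviation of a reading: 1.5 percentage points)

- in percentages every species weighs as the E in it: one G counts as two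
- for X the D are counted in
- as a solid, counted per litre of solution: D
- what was read earlier has a scatter of 1.5 percentage points, one standard deviation
- on the list of suspects stand: E + Q <-> X; E + X -> G; Q <-> J; D <-> X

* when, up to 15 d, the flask holds most X
* the amount of X, in percent of the E charged, at that time

But the elm run, this very flask followed so far, read X at 0% after 6.00 d. So I put that first answer back in: each X can take a second E by E + X -> G, and one G holds two E and one Q. The Q price of the E charge was therefore 0.100 M, half of [E] at the start. The Q charged less that price, 0.0800 M, I called the spare Q: what stands as Q and J together once the E has become G. With the price below the charge of Q, E was the limiting reagent.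

The readings gave a ladder. On the fastest rung, X reached 19% within 0.104 d. Next came the highest reading, 31% at 0.500 d, which with its scatter was my figure for the peak. Then X fell from 23% at 1.25 d to 13% at 2.50 d, a read half-life of 1.52 d. The limit of 15 d lay ten times further out, so I expected the flask to hold G and the 0.0800 M of spare Q there.

The forecast gave 0.45 d and 31.5%, earlier and higher than my figure, holding that “G is a dead end in a closed flask, so I expect no rebound later”.

The flask held most X at 0.385 d, with 29.3%: earlier than forecast, the height within the margin.

    E + Q ⇌ X (K = 14.0 M⁻¹, k = 0.0200 M⁻¹ min⁻¹)
    E + X → G (k = 0.0880 M⁻¹ min⁻¹)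
    Q ⇌ J (K = 0.410, k = 8.40 × 10⁻⁴ min⁻¹)
    D ⇌ X, rate k4*(cs4 - [X]) while solid is left; crystals form when [X] > cs4 (solubility = 9.40 mM, k = 0.580 min⁻¹)

At 15.0 d the flask held Q and J together at 0.0801 M, against the spare Q of 0.0800 M. A neighbouring flask had the same E but 0.045 M of Q, so its spare Q came out negative, −0.0550 M. There I reckoned two E per Q charged, which made G 45.0% of the E. That neighbour ended at 15.0 d with Q at 0%, 55% of its E unused, and G at 45.0%.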